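You read this flask at 2.5 d, and the question is whether half of the electrophile has reacted by then.

| setting | north | south-east | flask |
|---|---|---|---|
| electrophile | 13 mM | 30 mM | 20 mM |
| buffer base | 60 mM | 60 mM | 60.0 mM |
| buffer acid | 2 mM | 2 mM | 2.00 mM |
| gas | 2.7 mM (held) | 2.7 mM (held) | 2.7 mM (held) |
| remark | run made earlier | run made earlier |  |
| time |  |  | 2.5 d |

| run | time / d | electrophile / % | target / % |
|---|---|---|---|
| north | 0.500 | 95.0 | 1.4 |
| north | 1.04 | 87.8 | 13.7 |
| north | 1.67 | 77.6 | 22.1 |
| north | 2.08 | 72.4 | 30.0 |
| north | 2.50 | 65.2 | 35.7 |
| north | 3.00 | 59.9 | 40.4 |
| south-east | 0.208 | 97.5 | 0.4 |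
| south-east | 0.625 | 94.0 | 2.3 |
| south-east | 1.04 | 91.7 | 10.9 |
| south-east | 1.67 | 83.2 | 16.6 |
| south-east | 2.50 | 75.1 | 26.8 |
| south-east | 3.00 | 69.9 | 30.9 |

(each reading ± 1 percentage point)

* part of the electrophile that has reacted at 2.5 d
* pH of the solution at 2.5 d

- the numbers in the tables scatter with a standard deviation of 1 percentage point
- at the start none of the gas is in solution
- the earlier runs do not show the pH; that part of a forecast is a guess

Both runs start slowly and then fall along a nearly straight line, much like a dead time followed by a ramp, so I count turnovers. From the reading at 1.04 d to the last one, the north line has a slope worth 7.03 d per charge and the south-east line 8.99 d. Traced back to the full charge, the two lines give a mean dead time of 0.238 d. This flask's charge lies between those of the runs, so interpolating on the logarithm of the charge gives an estimate of 7.98 d. That is this flask's turnover time, the days the straight stretch would need to use up the whole charge.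

Now turn the question round. With the same dead time and a straight line, for half of the charge to be gone at the time of reading, the turnover time would have to be 4.52 d. My estimate for this flask is longer by a factor of 1.77, and even the value read from the north run stays above that mark. My count therefore gives 28.4 % of a turnover.

The forecast, a little higher, gives 30 %, with a range of 26.5 % to 33.5 %, and pH 7.6, with a range of 6.7 to 8.4. Of the pH it says: “pH is a guess”.

The flask gives 30.4 % of the electrophile reacted and pH 7.42, against 28.4 % from the count.

    electrophile + nucleophile → acid + target + leaving group (k = 0.0780 L mol⁻¹ min⁻¹)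
    protonated nucleophile ⇌ nucleophile + acid, settled at all times (K = 7.90 × 10⁻⁹ M)
    buffer acid ⇌ buffer base + acid, settled at all times (K = 5.00 × 10⁻⁶ M)
    gas ⇌ nucleophile, rate k4*(csat - [nucleophile]) (kL = 0.00300 min⁻¹)

At 1.05 d, the step to the target gives the electrophile a half-life of 4.4 d and the nucleophile a pseudo-first-order half-life of 0.35 d. Counted at those values, the time of reading holds 7.14 nucleophile half-lives but 0.568 electrophile half-lives, and 70 % of the electrophile remains in this flask. For a neighbouring flask with the same charges, read at 15 h, the turnover time 7.98 d and dead time give 4.85 %; that flask gives 5.24 %.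

Readings and results are simulated with constants of no real substance.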